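Ring A of the chromene (C4a, C5, C6, C7, C8, C8a) is a phloroglucinol whose oxygens at C5, C7 and C8a alternate around the ring. It is therefore cut at C6–C7 and unfolded into a linear 3,5,7-triketo ester, primed by the 4-oxygenated benzoyl group and carrying the prenyl on its alpha carbon. In one operation the key step opens a 2-pyrone to this chain and closes it by Claisen condensation, giving the aromatic ring with the C6 aroyl group, all three oxygens and the C8 prenyl in place. Its precursor is a 3-prenyl-4-hydroxy-2-pyrone bearing a 2-aryl-2-oxoethyl arm at the pyrone C6, the phenol masked as its methoxymethyl ether.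

Key step: step 4

Remark: the target is achiral (no stereocentre, no stereogenic double bond), so no stereocontrol is needed. Prenyl acetate is taken as the prenyl source because palladium-catalysed C3-allylation of 4-hydroxy-2-pyrones is more dependable than direct alkylation with a prenyl halide.

Step 1
Reactants: 1 methyl 4-hydroxybenzoate
Product: 2 methyl 4-(methoxymethoxy)benzoate
Conditions: NaH (1.1 equiv), DMF, 0 °C; MOMCl (1.2 equiv), 0 °C → rt
Reagents that add atoms: chloromethyl methyl ether (MOMCl), COCCl
Why: Williamson-type O-alkylation of the sodium phenoxide with the highly reactive alpha-chloro ether is fast at 0 °C and leaves the methyl ester untouched.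

Step 2
Reactants: 3 triacetic acid lactone (4-hydroxy-6-methyl-2H-pyran-2-one, 1.3 equiv); 4 prenyl acetate (3-methylbut-2-en-1-yl acetate)
Product: 5 4-hydroxy-6-methyl-3-(3-methylbut-2-en-1-yl)-2H-pyran-2-one
Conditions: Pd(PPh3)4 (5 mol%), DBU (1.0 equiv), toluene, 60 °C; dilute HCl work-up
Reagents that add atoms: none
Why: Tsuji–Trost allylation in which the soft pyronate attacks the unsubstituted terminus of the 1,1-dimethylallylpalladium intermediate; because O-allylated pyrone is re-ionised by zerovalent palladium, the material should funnel to the thermodynamically preferred C3-prenyl product, and the slight excess of 3 limits double allylation.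

Step 3
Reactants: 5 4-hydroxy-6-methyl-3-(3-methylbut-2-en-1-yl)-2H-pyran-2-one; 2 methyl 4-(methoxymethoxy)benzoate
Product: 6 4-hydroxy-6-{2-[4-(methoxymethoxy)phenyl]-2-oxoethyl}-3-(3-methylbut-2-en-1-yl)-2H-pyran-2-one
Conditions: LiN(iPr)2 (LDA, 3.2 equiv), THF–DMPU, −78 °C; then 2 (1.0 equiv), −78 → 0 °C; aq. NH4Cl, then cold 1 M HCl to pH 3
Reagents that add atoms: none
Why: Crossed Claisen-type acylation in which two equivalents of amide base form the pyronate dianion by lateral deprotonation of the C6 methyl, this vinylogous carbanion adds to the non-enolisable ester 2, and the third equivalent removes the doubly activated methylene proton of the product, which drives the condensation and prevents a second addition.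

Step 4
Reactants: 6 4-hydroxy-6-{2-[4-(methoxymethoxy)phenyl]-2-oxoethyl}-3-(3-methylbut-2-en-1-yl)-2H-pyran-2-one
Product: 8 [4-(methoxymethoxy)phenyl][2,4,6-trihydroxy-3-(3-methylbut-2-en-1-yl)phenyl]methanone, via magnesium-chelated triketo ester 7 (not isolated)
Conditions: Mg(OMe)2 (8 equiv), MeOH, reflux, N2; then cold 1 M HCl to pH 3
Reagents that add atoms: none
Why: Methoxide adds to the lactone carbonyl of the magnesium pyronate and the ring opens to the chelated triketo ester 7, whose methylene between the aroyl and the C5 ketone (future C6) is the most acidic carbon; it attacks the ester carbonyl (future C7), and loss of methoxide followed by tautomerisation to the arene makes the sequence irreversible. The closest known reaction type is the base-mediated Claisen-mode cyclisation of 6-(2-oxoalkyl)-4-hydroxy-2-pyrones and 3,5,7-triketo esters to acylphloroglucinols, applied here to a chain with an alpha-prenyl group. Ring A closes in a 6-exo-trig mode, the ester C=O lying outside the forming ring and the 5,7-diketonate reacting as a 6-enolexo nucleophile. No stereocentre is created, and the one in 7 disappears on aromatisation. The selectivity needed is Claisen over aldol folding: attack of the ester alpha carbon on the aryl ketone would give a quaternary carbon bearing prenyl and CO2Me that cannot dehydrate to an arene and so reverts by retro-aldol, while the para-alkoxy group lowers the electrophilicity of that ketone and magnesium chelation holds the diketonate as the nucleophile. The MOM ether, the prenyl alkene and the aryl ketone are inert to methoxide.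

Step 5
Reactants: 8 [4-(methoxymethoxy)phenyl][2,4,6-trihydroxy-3-(3-methylbut-2-en-1-yl)phenyl]methanone; 9 3-chloro-3-methylbut-1-yne (1.5 equiv)
Product: 10 {2,6-dihydroxy-4-[(2-methylbut-3-yn-2-yl)oxy]-3-(3-methylbut-2-en-1-yl)phenyl}[4-(methoxymethoxy)phenyl]methanone
Conditions: DBU (1.3 equiv), CuCl2·2H2O (1 mol%), MeCN, 0 °C
Reagents that add atoms: none
Why: Copper-catalysed propargylic substitution (O-alkylation through a copper acetylide/allenylidene species) in which the hydroxyl para to the ketone, the most acidic and the only one not flanking the carbonyl, should take the tertiary propargyl group with one equivalent of base while the two ortho hydroxyls stay free.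

Step 6
Reactants: 10 {2,6-dihydroxy-4-[(2-methylbut-3-yn-2-yl)oxy]-3-(3-methylbut-2-en-1-yl)phenyl}[4-(methoxymethoxy)phenyl]methanone
Product: 11 {2-hydroxy-6-methoxy-4-[(2-methylbut-3-yn-2-yl)oxy]-3-(3-methylbut-2-en-1-yl)phenyl}[4-(methoxymethoxy)phenyl]methanone
Conditions: MeI (1.1 equiv), K2CO3 (1.2 equiv), acetone, 25 → 40 °C
Reagents that add atoms: iodomethane (MeI), CI
Why: Williamson O-methylation under mild carbonate conditions, in which the ketone can hydrogen-bond only one ortho hydroxyl at a time and should prefer the one buttressed by the prenyl group, so the hydroxyl next to the unsubstituted ring carbon is the freer and less hindered nucleophile, and once it is methylated the remaining hydroxyl is locked in the chelate and resists further alkylation.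

Step 7
Reactants: 11 {2-hydroxy-6-methoxy-4-[(2-methylbut-3-yn-2-yl)oxy]-3-(3-methylbut-2-en-1-yl)phenyl}[4-(methoxymethoxy)phenyl]methanone
Product: 13 [7-hydroxy-5-methoxy-2,2-dimethyl-8-(3-methylbut-2-en-1-yl)-2H-chromen-6-yl][4-(methoxymethoxy)phenyl]methanone, via ortho-allenylphenol 12 (not isolated)
Conditions: o-xylene, 140 °C, N2
Reagents that add atoms: none
Why: Aromatic propargyl Claisen rearrangement in which the [3,3] shift is productive only at the single unsubstituted ortho carbon, tautomerisation gives the ortho-allenylphenol 12, and a 1,5-hydrogen shift followed by oxa-6π-electrocyclisation closes the 2,2-dimethyl-2H-chromene, a reagent-free cascade accelerated by the gem-dimethyl group.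

Step 8
Reactants: 13 [7-hydroxy-5-methoxy-2,2-dimethyl-8-(3-methylbut-2-en-1-yl)-2H-chromen-6-yl][4-(methoxymethoxy)phenyl]methanone
Product: 14 vismiaphenone F
Conditions: HCl (1.25 M in MeOH), 25 °C, monitored; NaHCO3 quench
Reagents that add atoms: none
Why: Acid-catalysed acetal exchange (methanolysis of the aryl MOM ether) should be much faster at room temperature than protonation of the prenyl or chromene double bond, and the C7 hydroxyl, held in the hydrogen bond to the ketone, is a poor nucleophile for chroman formation.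

Compound list
1 | methyl 4-hydroxybenzoate | COC(=O)c1ccc(O)cc1 | starting material
2 | methyl 4-(methoxymethoxy)benzoate | COCOc1ccc(cc1)C(=O)OC | intermediate
3 | triacetic acid lactone (4-hydroxy-6-methyl-2H-pyran-2-one) | Cc1cc(O)cc(=O)o1 | starting material
4 | prenyl acetate (3-methylbut-2-en-1-yl acetate) | CC(=O)OCC=C(C)C | starting material
5 | 4-hydroxy-6-methyl-3-(3-methylbut-2-en-1-yl)-2H-pyran-2-one | Cc1cc(O)c(CC=C(C)C)c(=O)o1 | intermediate
6 | 4-hydroxy-6-{2-[4-(methoxymethoxy)phenyl]-2-oxoethyl}-3-(3-methylbut-2-en-1-yl)-2H-pyran-2-one | COCOc1ccc(cc1)C(=O)Cc1cc(O)c(CC=C(C)C)c(=O)o1 | intermediate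
7 | methyl 7-[4-(methoxymethoxy)phenyl]-2-(3-methylbut-2-en-1-yl)-3,5,7-trioxoheptanoate (racemic, present as its magnesium chelate, not isolated) | COC(=O)C(CC=C(C)C)C(=O)CC(=O)CC(=O)c1ccc(OCOC)cc1 | intermediate
8 | [4-(methoxymethoxy)phenyl][2,4,6-trihydroxy-3-(3-methylbut-2-en-1-yl)phenyl]methanone | COCOc1ccc(cc1)C(=O)c1c(O)cc(O)c(CC=C(C)C)c1O | intermediate
9 | 3-chloro-3-methylbut-1-yne | CC(C)(Cl)C#C | starting material
10 | {2,6-dihydroxy-4-[(2-methylbut-3-yn-2-yl)oxy]-3-(3-methylbut-2-en-1-yl)phenyl}[4-(methoxymethoxy)phenyl]methanone | COCOc1ccc(cc1)C(=O)c1c(O)cc(OC(C)(C)C#C)c(CC=C(C)C)c1O | intermediate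
11 | {2-hydroxy-6-methoxy-4-[(2-methylbut-3-yn-2-yl)oxy]-3-(3-methylbut-2-en-1-yl)phenyl}[4-(methoxymethoxy)phenyl]methanone | COCOc1ccc(cc1)C(=O)c1c(OC)cc(OC(C)(C)C#C)c(CC=C(C)C)c1O | intermediate
12 | {2,4-dihydroxy-6-methoxy-5-(3-methylbuta-1,2-dien-1-yl)-3-(3-methylbut-2-en-1-yl)phenyl}[4-(methoxymethoxy)phenyl]methanone (not isolated) | COCOc1ccc(cc1)C(=O)c1c(OC)c(C=C=C(C)C)c(O)c(CC=C(C)C)c1O | intermediate
13 | [7-hydroxy-5-methoxy-2,2-dimethyl-8-(3-methylbut-2-en-1-yl)-2H-chromen-6-yl][4-(methoxymethoxy)phenyl]methanone | COCOc1ccc(cc1)C(=O)c1c(OC)c2C=CC(C)(C)Oc2c(CC=C(C)C)c1O | intermediate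
14 | vismiaphenone F, (4-hydroxyphenyl)[7-hydroxy-5-methoxy-2,2-dimethyl-8-(3-methylbut-2-en-1-yl)-2H-chromen-6-yl]methanone | COc1c2c(c(CC=C(C)C)c(O)c1C(=O)c1ccc(O)cc1)OC(C)(C)C=C2 | target

Total step count: 8. Longest linear sequence: 7 steps (3 → 5 → 6 → 8 → 10 → 11 → 13 → 14; the branch from 1 through 2 is equally long).

Steps most likely to fail

Step 4. The pyronate may resist ring opening, or the opened chain may lose its aroyl group by retro-Claisen cleavage faster than the hindered, alpha-branched ester is attacked, so that ring closure stalls. The fallback moves the prenylation behind the fold and sets out from 3 and 2. The dianion of 3 (LiN(iPr)2, THF, −78 °C) is acylated with 2 to give 4-hydroxy-6-{2-[4-(methoxymethoxy)phenyl]-2-oxoethyl}-2H-pyran-2-one F1. Mg(OMe)2 in refluxing methanol should fold this unbranched pyrone, the parent case of the cyclisation, through methyl 7-[4-(methoxymethoxy)phenyl]-3,5,7-trioxoheptanoate F2 to [4-(methoxymethoxy)phenyl](2,4,6-trihydroxyphenyl)methanone F3. Both folding modes are open for this chain, and the magnesium reagent is the one expected to steer it to the Claisen mode. Ring A of F3 is symmetrical, so C-prenylation with a limiting amount of prenyl bromide (aq. KOH, 0 °C) can only give one mono-prenyl product, and the fallback comes back to the route at 8.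

Step 3. Attack of the aggregated dianion on the electron-rich, deactivated benzoate may be slow, and proton transfer from the acidic product to unreacted dianion may then stop the conversion. The fallback replaces the ester by the more electrophilic aldehyde and corrects the oxidation level afterwards; it sets out from 5. The dianion of 5 should add to 4-(methoxymethoxy)benzaldehyde F4 (from 4-hydroxybenzaldehyde, NaH and MOMCl) to give racemic 4-hydroxy-6-{2-hydroxy-2-[4-(methoxymethoxy)phenyl]ethyl}-3-(3-methylbut-2-en-1-yl)-2H-pyran-2-one F5. Oxidation of the benzylic alcohol under neutral conditions (activated MnO2, CH2Cl2, rt), chosen to avoid dehydration to the styrylpyrone, comes back to the route at 6.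

Step 6. The two ortho hydroxyls may be discriminated poorly, or methylation may run on to the dimethyl ether. The fallback is a protecting-group relay in which a bulky silyl chloride marks the unhindered hydroxyl; it sets out from 10. TIPSCl and imidazole in DMF should silylate only the hydroxyl next to the ring CH, giving {2-hydroxy-4-[(2-methylbut-3-yn-2-yl)oxy]-3-(3-methylbut-2-en-1-yl)-6-[(triisopropylsilyl)oxy]phenyl}[4-(methoxymethoxy)phenyl]methanone F6. The remaining chelated hydroxyl is capped with MOMCl and NaH in DMF to give {2-(methoxymethoxy)-4-[(2-methylbut-3-yn-2-yl)oxy]-3-(3-methylbut-2-en-1-yl)-6-[(triisopropylsilyl)oxy]phenyl}[4-(methoxymethoxy)phenyl]methanone F7. TBAF in THF frees {6-hydroxy-2-(methoxymethoxy)-4-[(2-methylbut-3-yn-2-yl)oxy]-3-(3-methylbut-2-en-1-yl)phenyl}[4-(methoxymethoxy)phenyl]methanone F8, whose single hydroxyl is methylated (MeI, K2CO3, acetone) to {6-methoxy-2-(methoxymethoxy)-4-[(2-methylbut-3-yn-2-yl)oxy]-3-(3-methylbut-2-en-1-yl)phenyl}[4-(methoxymethoxy)phenyl]methanone F9. Heating in o-xylene at 140 °C gives [5-methoxy-7-(methoxymethoxy)-2,2-dimethyl-8-(3-methylbut-2-en-1-yl)-2H-chromen-6-yl][4-(methoxymethoxy)phenyl]methanone F10. Methanolic HCl then removes both MOM groups, and the fallback comes back to the route at 14.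

Further compounds
F1 | step 4 | 4-hydroxy-6-{2-[4-(methoxymethoxy)phenyl]-2-oxoethyl}-2H-pyran-2-one | COCOc1ccc(cc1)C(=O)Cc1cc(O)cc(=O)o1
F2 | step 4 | methyl 7-[4-(methoxymethoxy)phenyl]-3,5,7-trioxoheptanoate | COC(=O)CC(=O)CC(=O)CC(=O)c1ccc(OCOC)cc1
F3 | step 4 | [4-(methoxymethoxy)phenyl](2,4,6-trihydroxyphenyl)methanone | COCOc1ccc(cc1)C(=O)c1c(O)cc(O)cc1O
F4 | step 3 | 4-(methoxymethoxy)benzaldehyde | COCOc1ccc(C=O)cc1
F5 | step 3 | 4-hydroxy-6-{2-hydroxy-2-[4-(methoxymethoxy)phenyl]ethyl}-3-(3-methylbut-2-en-1-yl)-2H-pyran-2-one (racemic) | COCOc1ccc(cc1)C(O)Cc1cc(O)c(CC=C(C)C)c(=O)o1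
F6 | step 6 | {2-hydroxy-4-[(2-methylbut-3-yn-2-yl)oxy]-3-(3-methylbut-2-en-1-yl)-6-[(triisopropylsilyl)oxy]phenyl}[4-(methoxymethoxy)phenyl]methanone | COCOc1ccc(cc1)C(=O)c1c(O[Si](C(C)C)(C(C)C)C(C)C)cc(OC(C)(C)C#C)c(CC=C(C)C)c1O
F7 | step 6 | {2-(methoxymethoxy)-4-[(2-methylbut-3-yn-2-yl)oxy]-3-(3-methylbut-2-en-1-yl)-6-[(triisopropylsilyl)oxy]phenyl}[4-(methoxymethoxy)phenyl]methanone | COCOc1ccc(cc1)C(=O)c1c(O[Si](C(C)C)(C(C)C)C(C)C)cc(OC(C)(C)C#C)c(CC=C(C)C)c1OCOC
F8 | step 6 | {6-hydroxy-2-(methoxymethoxy)-4-[(2-methylbut-3-yn-2-yl)oxy]-3-(3-methylbut-2-en-1-yl)phenyl}[4-(methoxymethoxy)phenyl]methanone | COCOc1ccc(cc1)C(=O)c1c(O)cc(OC(C)(C)C#C)c(CC=C(C)C)c1OCOC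
F9 | step 6 | {6-methoxy-2-(methoxymethoxy)-4-[(2-methylbut-3-yn-2-yl)oxy]-3-(3-methylbut-2-en-1-yl)phenyl}[4-(methoxymethoxy)phenyl]methanone | COCOc1ccc(cc1)C(=O)c1c(OC)cc(OC(C)(C)C#C)c(CC=C(C)C)c1OCOC
F10 | step 6 | [5-methoxy-7-(methoxymethoxy)-2,2-dimethyl-8-(3-methylbut-2-en-1-yl)-2H-chromen-6-yl][4-(methoxymethoxy)phenyl]methanone | COCOc1ccc(cc1)C(=O)c1c(OC)c2C=CC(C)(C)Oc2c(CC=C(C)C)c1OCOC
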